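(Readings and results were computed for substances that don't exist, noise included.)

The slowness of these flasks is read here not in hours but in enzyme-time, the enzyme charged multiplied by the hours run.

| flask | starting material | second substrate | enzyme | remark |
|---|---|---|---|---|
| dawn | 20 mM | 22 mM | 5 µM | run made earlier |
| summer | 20 mM | 22 mM | 7.5 µM | run made earlier |
| flask | 20 mM | 22.0 mM | 10 µM |  |

| run | time / h | product / % | starting material / % |
|---|---|---|---|
| dawn | 0.500 | 12 | 86 |
| dawn | 1.33 | 22 | 77 |
| dawn | 2.50 | 36 | 62 |
| dawn | 4.00 | 41 | 57 |
| summer | 0.333 | 11 | 87 |
| summer | 0.667 | 20 | 78 |
| summer | 1.50 | 34 | 69 |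
| summer | 4.00 | 51 | 51 |

(readings scatter by 2 percentage points)

- factor on the rate of making product when 50% of the starting material are converted if enzyme is charged twice over
- factor on the rate when 50% of the starting material are converted if enzyme is charged at 2.0 µM instead

- what was read earlier has a scatter of 2 percentage points, one standard deviation

The charges of starting material and second substrate are the same in dawn, summer and the flask, so a factor taken at equal conversion compares enzyme charges with those two held fixed. What has to be known well is the order in enzyme, the exponent on the ratio of enzyme charges. Its zero of the scale is order 1, where the rate follows the charge exactly. An error of 0.5 in the order would move the doubling factor by a factor 1.41 and the factor for 2.0 µM by 2.24.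

Dawn at 2.50 h and summer at 1.50 h show close fractions of product, 36% and 34%, and their mean rates read an order of 1.12, with a scatter of 0.200. That reading lies nearer to order 1 than its scatter, so this reckoning keeps order 1, which gives 2 and 0.200 against the enzyme charge of the flask. Summer shows 51% of the starting material left at 4.00 h, which gives a reading of 30.0 µM·h, with the scatter of that point, for the enzyme-time to 50% conversion, enzyme charge times hours needed.

The forecast gives 2 (1.75 to 2.35) and 0.2 (0.13 to 0.27), because “the curves overlay within the 2-point scatter”.

The flask gives 2.01 and 0.199.

    starting material + enzyme ⇌ starting complex (K = 1400 L mol⁻¹, k = 630 L mol⁻¹ s⁻¹)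
    2 starting complex → spent catalyst (k = 57.0 L mol⁻¹ s⁻¹)
    second substrate + starting complex ⇌ ternary complex (K = 21.0 L mol⁻¹, k = 4200 L mol⁻¹ s⁻¹)
    ternary complex → enzyme + product (k = 1.20 s⁻¹)

The flask stands at 50% conversion at 2.82 h, an enzyme-time of 28.2 µM·h, and the 30.0 µM·h read from summer reckons 3.00 h for the enzyme charge of the flask. Carried to 2.0 µM, the same reading gives an estimate of 15.0 h. At 4.00 h in the flask, starting material has a half-life of 3.0 h by its forward binding to enzyme alone, longer than the 0.058 h of second substrate by its forward passing into ternary complex alone. At that time in the flask, enzyme is 1.01% of the catalyst charged and spent catalyst, outside the working round and counted by the catalyst it holds, is 89.3%.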